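All runs were computed on assumed constants; the scatter is artificial.

1. The constants are not given, so they have to be read from the plateaus of the earlier runs.

| flask | substrate | reagent | remark | time |
|---|---|---|---|---|
| red | 0.40 M | 0.50 equiv | run made earlier |  |
| ochre | 0.40 M | 0.34 equiv | run made earlier |  |
| blue | 0.40 M | 0.75 equiv | run made earlier |  |
| Monday's | 0.40 M | 0.500 equiv (fed, over 4.00 min) | a stirred flask in which reagent is dosed at a steady rate over 4.00 min without added volume, worked up at 5.0 min | 5.0 min |
| Saturday's | 0.40 M (fed, over 4.00 min) | 0.500 equiv | all but substrate at the start; substrate goes in evenly over 4.00 min, the run ends at 5.0 min | 5.0 min |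
| Friday's | 0.40 M | 0.500 equiv | a closed flask charged with all of it at once and left for 5.0 min | 5.0 min |
| Tuesday's | 0.40 M | 0.500 equiv | one stirred flow tank at steady state, fed with the mixture as stated, mean residence time 5.0 min |  |

| run | time / min | target / % | substrate / % |
|---|---|---|---|
| red | 0.417 | 29.8 | 54.4 |
| red | 0.667 | 31.7 | 50.7 |
| red | 1.00 | 33.0 | 49.6 |
| red | 2.00 | 34.1 | 50.4 |
| red | 3.00 | 33.7 | 51.1 |
| red | 5.00 | 33.2 | 49.1 |
| ochre | 0.417 | 23.0 | 64.9 |
| ochre | 1.33 | 25.6 | 62.8 |
| ochre | 2.00 | 25.3 | 62.7 |
| ochre | 3.00 | 25.9 | 61.9 |
| ochre | 5.00 | 25.4 | 62.8 |
| ochre | 6.00 | 24.0 | 63.1 |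
| blue | 0.500 | 38.2 | 38.1 |
| blue | 0.833 | 41.8 | 34.9 |
| blue | 1.33 | 43.3 | 32.9 |
| blue | 2.00 | 44.1 | 33.0 |
| blue | 4.00 | 43.6 | 33.3 |
| blue | 6.00 | 43.6 | 33.1 |

(scatter of a reading: 0.5 percentage points)

- the stated concentrations are those of everything mixed, before any reaction; amounts are the same in each set-up
- the feed brings no volume worth counting
- the earlier runs were made in a closed, stirred flask
- a reading or a percentage of target counts all its forms, free or not
- a reading of substrate is of its free form alone

- the set-up with the highest amount of target at the outlet or at the end, in percent of the substrate put in ("none" if the first two lie within 2 percentage points) (Monday's / Saturday's / Friday's / Tuesday's / none)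
- amount of target at the outlet or at the end, in percent of the substrate put in, Monday's
- amount of target at the outlet or at the end, in percent of the substrate put in, Saturday's
- amount of target at the outlet or at the end, in percent of the substrate put in, Friday's
- amount of target at the outlet or at the end, in percent of the substrate put in, Tuesday's

2. A bench rule says that one reagent gives one target, so a plateau should equal the reagent charged. The mean plateaus read 25.2 % in ochre, 33.7 % in red and 43.8 % in blue. Target per reagent charged therefore reads 0.742, 0.673 and 0.584, lower in blue than in ochre.

3. This shortfall is what needs reckoning. Let B be the free reagent concentration, and assume that each reagent turned into target is accompanied by a loss of gB reagent. The slope of plateau against charge is then the target share at the charged B. From red to blue the slope reads 0.404 at a mean charged B of 0.250 M, which gives g = 5.90 /M, a selectivity factor per unit of B. Ochre to red reads 5.35 /M.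

4. The border of the bench rule is gB well below one. At Friday's charge gB is 1.18, so Friday's should stay near 33.7 %. Saturday's starts with the same B, so it should read the same.

5. Red's approach to its plateau reads a reagent life of 0.370 min, shorter than the feed of 4.00 min. Monday's should therefore hold B near 0.0185 M, which gives 45.1 %. Tuesday's tank, with B near 0.0148 M, should give 42.6 %.

6. The forecast gave 33.5 %, 33.5 %, 33.6 % and 31.3 % in the order asked, with best none, reasoning that “That points to a reversible reaction at equilibrium, not a consumption-limited one.”, and it differs from the reckoning here for Monday's and Tuesday's.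

    substrate + reagent → target (k = 17.4 /M/min)
    substrate + 2 reagent → side product (k = 48.9 /M²/min)
    substrate + target ⇌ idle adduct, settled at all times (K = 1.60 /M)

The best set-up is Monday's, with 47.3 %, above Tuesday's 44.3 %, while Saturday's gives 33.5 % and Friday's 33.5 %. Side product ends at 1.25 % in Monday's and 8.25 % in Friday's. Monday's highest reagent concentration was 0.0139 M, and with g = 5.90 /M this makes gB 0.0820 at that peak; reagent stood lower before and after it, so holding the peak for the whole run gives a lower bound of 46.2 % for Monday's target, under the flask's 47.3 %.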